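Slowness is the question here: the loss of J drags on in the late readings, and the excess of D over J depends on how far c_J/c_D falls by the end.

common to all: X 2.9 mM (held)

| flask | J | D | E | remark | time |
|---|---|---|---|---|---|
| south-west | 0.040 M | 0.040 M | 0.46 mM | run made earlier |  |
| west | 0.16 M | 0.16 M | 0.46 mM | run made earlier |  |
| north | 0.079 M | 0.079 M | 0.23 mM | run made earlier |  |
| flask | 0.079 M | 0.079 M | 0.46 mM |  | 10 d |

- south-west (time / d: D / %, J / %, Q / %): 1.04: 48.1, 6.3, 29.6; 2.08: 46.2, 1.4, 27.0; 3.00: 46.8, 3.3, 24.1; 4.00: 46.5, 0, 24.1; 5.00: 45.2, 1.5, 25.9; 6.00: 44.5, 0.2, 26.9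
- west (time / d: D / %, J / %, Q / %): 0.417: 48.8, 31.6, 14.7; 1.25: 50.0, 16.6, 22.8; 2.00: 47.3, 10.1, 23.3; 3.00: 47.1, 6.5, 23.6; 5.00: 47.3, 3.0, 25.4; 6.00: 47.1, 2.1, 26.0
- north (time / d: D / %, J / %, Q / %): 0.500: 50.4, 25.6, 20.3; 0.833: 48.8, 17.4, 23.5; 1.67: 48.1, 7.6, 22.2; 3.00: 47.2, 4.9, 24.3; 6.00: 45.8, 1.7, 27.8

(scatter of a reading: 1 percentage point)

- E is single-handed; J and D are mirror images of each other, charged as a racemate, each of them at the stated concentration
- at the start none of X is in solution

- whether the excess of D over J among what is left of the two reaches 90% by 10 d (no / yes)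
- the highest excess of D over J among what is left of the two up to 10 d

An excess of 90% needs c_J/c_D of 0.0526. Between 3.00 d and 6.00 d, the north readings lose J at 0.353 d⁻¹: this is the tail slope, the mean fall of ln c_J per unit time over a late window of a run, read from two scattered readings. The west readings give 0.377 d⁻¹ over the same days, with twice the c_J of the north run. The flask has the charged c_J of the north run and the charged c_E of the west run, so I apply the tail slope to it and hold it steady as an estimate. Starting from the north ratio of 0.104 at 3.00 d, I reckon 0.0526 is reached at 4.93 d, earlier than 10 d. At 10 d the ratio stands at 0.00878, an excess of 98.3%, so I say yes.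

The forecast says yes with a top of 97.5%, below my figure: "The flask should behave like south-west or better than north".

The flask gives yes and 96.5%.

    Q ⇌ L (k = 7.32 × 10⁻⁴ min⁻¹)
    2 E → G (k = 7.21 M⁻¹ min⁻¹)
    Z + E + D → E + L (k = 158 M⁻² min⁻¹)
    Z + E + J → E + Q (k = 6050 M⁻² min⁻¹)
    X ⇌ Z, rate k5*(csat - [Z]) (kL = 0.0499 min⁻¹)

The flask reaches 90% at 3.88 d and ends with c_J/c_D of 0.0176, a third of 0.0526. From 5.00 d to 10.0 d, E in the flask falls from 2.05% to 1.04%, about half. The tail slope of 0.353 d⁻¹, carried over those days from J at 1.80%, lands at 0.308%, but the flask holds 0.788%, so its own mean slope over those days is 0.165 d⁻¹.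

The data were generated by integration with made-up constants, and the scatter is random.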